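**Plan**
1. Retrosynthesis first cuts, in one event, the bonds C5=C6 and C7–C8 of the cycloheptene (azulene locants of the target: C1 C(CH2OH), C2 CHMe, C3a C(CHO), C4 CHOH, C5 CMe, C8a ring-fusion CH). This removes the unsubstituted C6–C7 bridge as a vinylphosphonium salt. Next come the C2'–C3' bond of the side chain (alkylborane + bromobutenolide) and the acetyl unit on C4.
2. The enabling feature is the arc C8a–C8H2–C7H2–C6H=C5(Me)–C4H(OH) of ring A. C8 is a plain CH2 on the ring-fusion carbon (a primary radical from a bromide), C5 is a methyl-bearing sp2 carbon beside the carbinol (a methyl ketone in disguise), C6 and C7 carry only hydrogen, and both arms stand cis on the adjacent cyclopentane carbons C8a and C3a.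
3. Forward: Diels–Alder reaction of a menthyloxybutenolide with (E)-piperylene gives a cyclohexene, which is cleaved and re-closed by aldol condensation to the cyclopentene carbaldehyde (ring B). Its two quaternary carbons are completed, a radical–polar crossover [5+2] annulation closes ring A, and the side chain is joined last.
4. Stereochemistry: the menthyloxy acetal fixes the absolute sense at C8a/C1, the endo/ortho Diels–Alder reaction sets C2, the cis-fused lactone enolate sets C1, anti attack on an enol silane sets C3a, and a chelate-controlled addition sets C4. The ring alkene is Z by ring size and the side-chain geometry is inherited from the butenolide ring.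

Key step: step 14

Remark: C-locants in the Why lines are those of the hydroazulene of the target; where a name and a SMILES string differ, the SMILES string holds.

**Step 1**
Reactants: 1 5-hydroxyfuran-2(5H)-one; 2 (+)-menthol
Product: 3 (5S)-5-[(1S,2R,5S)-menthyloxy]furan-2(5H)-one
Conditions: 10-camphorsulfonic acid (cat.), toluene, reflux, Dean–Stark; crystallisation from hexane at −20 °C, mother liquor re-equilibrated with acid
Reagents that add atoms: none
Why: Acid-catalysed acetalisation of the pseudo-acid, in which the two C5 epimers interconvert and the (5S) epimer should be harvested by crystallisation-induced diastereomer transformation (mirror image of the established l-menthyl case), fixing the absolute configuration of the route.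

**Step 2**
Reactants: 3 (5S)-5-menthyloxyfuran-2(5H)-one; 4 (E)-penta-1,3-diene
Product: 5 3-(menthyloxy)-7-methyl-3a,4,7,7a-tetrahydro-2-benzofuran-1(3H)-one (cis-fused; methyl cis to the lactone carbonyl; menthyloxy on the face of the two ring-fusion hydrogens)
Conditions: toluene, BHT (cat.), 120 °C, sealed tube
Reagents that add atoms: none
Why: Thermal Diels–Alder reaction in which the diene adds to the butenolide face opposite the menthyloxy group, its methyl-bearing terminus bonds to the carbon α to the carbonyl (ortho rule) and the endo transition state puts the methyl group cis to the lactone carbonyl, which sets the future C8a, C1 and C2.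

**Step 3**
Reactants: 5 Diels–Alder adduct; 6 acetaldehyde
Product: 7 7a-(1-hydroxyethyl) derivative of 5 (cis fusion kept; carbinol carbon as a mixture)
Conditions: LiN(iPr)2, THF, −78 °C; MeCHO, −78 °C; NH4Cl (aq.) at −78 °C
Reagents that add atoms: none
Why: Aldol addition of the lithium lactone enolate at the ring-fusion carbon, where the bicyclic lactone can only stay cis-fused, so the aldehyde enters on the convex face and the future C1 quaternary centre is fixed (the carbinol centre is removed in step 4).

**Step 4**
Reactants: 7 aldol adduct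
Product: 8 3-(menthyloxy)-7-methyl-7a-vinyl-3a,4,7,7a-tetrahydro-2-benzofuran-1(3H)-one
Conditions: Ph2S[OC(CF3)2Ph]2, CH2Cl2, 0 → 20 °C
Reagents that add atoms: none
Why: Dehydration through the alkoxysulfurane (E2-type elimination), in which the carbinol is flanked by a quaternary carbon so that only the methyl group can lose hydrogen and a vinyl group must result.

**Step 5**
Reactants: 8 vinyl menthyloxy lactone
Product: 10 7-methyl-7a-vinyl-3a,4,7,7a-tetrahydro-2-benzofuran-1(3H)-one (cis-fused; methyl cis to C=O), via lactol 9 (not isolated)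
Conditions: 2 M HCl, 1,4-dioxane, 60 °C; then NaOH to pH 9–10, NaBH4, 0 → 20 °C; then 2 M HCl to pH 2
Reagents that add atoms: water (O)
Why: Hydrolysis of the acyloxy acetal frees the auxiliary and the lactol, whose open aldehyde form is reduced by borohydride, and acid lactonisation returns the cis-fused γ-lactone with the three ring stereocentres untouched.

**Step 6**
Reactants: 10 cis-fused vinyl lactone
Product: 12 methyl 2-(bromomethyl)-6-methyl-1-vinylcyclohex-4-ene-1-carboxylate (CO2Me, CH2Br and CH3 all cis), via bromo acid 11 (not isolated)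
Conditions: BBr3, CH2Cl2, −78 → 0 °C; H2O; then Me3SiCHN2, MeOH/toluene, 0 °C
Reagents that add atoms: boron tribromide (BrB(Br)Br); (trimethylsilyl)diazomethane (C[Si](C)(C)C=[N+]=[N-])
Why: Lewis acid-mediated lactone cleavage in which bromide attacks the activated primary O–CH2 carbon in an SN2 step (alkyl–oxygen cleavage), followed by esterification of the hindered acid with the diazoalkane, giving the primary bromide as radical precursor and the ester as masked CH2OH.

**Step 7**
Reactants: 12 bromo ester
Product: 13 methyl 4-(bromomethyl)-2-methyl-3-vinyl-7-oxabicyclo[4.1.0]heptane-3-carboxylate (epoxide face not defined)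
Conditions: mCPBA, NaHCO3, CH2Cl2, 0 °C
Reagents that add atoms: 3-chloroperoxybenzoic acid (O=C(OO)c1cccc(Cl)c1)
Why: Prilezhaev epoxidation, in which the cis-disubstituted ring alkene is far more nucleophilic and accessible than the vinyl group on the quaternary carbon, and the epoxide configuration is irrelevant because both carbons become aldehydes.

**Step 8**
Reactants: 13 epoxide
Product: 14 3-(bromomethyl)-4-(methoxycarbonyl)-5-methyl-4-vinylhexanedial
Conditions: H5IO6, THF/Et2O, 0 → 20 °C
Reagents that add atoms: periodic acid (OI(=O)(O)(O)(O)O)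
Why: Periodic acid opens the epoxide to the glycol and cleaves it in the same flask (glycol cleavage) to the 1,6-dialdehyde, leaving vinyl, ester and bromide alone.

**Step 9**
Reactants: 14 dialdehyde
Product: 15 methyl 5-(bromomethyl)-4-formyl-2-methyl-1-vinylcyclopent-3-ene-1-carboxylate
Conditions: (PhCH2)2NH·CF3CO2H (0.3 equiv), benzene, 50 °C
Reagents that add atoms: none
Why: Amine salt-catalysed intramolecular aldol condensation in which the enamine of the unbranched CH2CHO arm attacks the α-branched aldehyde and dehydration gives the conjugated cyclopentene carbaldehyde (ring B), the methyl-bearing centre being spared because its aldehyde acts only as acceptor.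

**Step 10**
Reactants: 15 cyclopentene carbaldehyde
Product: 16 methyl 2-(bromomethyl)-5-methyl-3-{[(triethylsilyl)oxy]methylidene}-1-vinylcyclopentane-1-carboxylate (enol ether geometry not defined)
Conditions: RhCl(PPh3)3 (2 mol %), Et3SiH, benzene, 50 °C
Reagents that add atoms: triethylsilane (CC[SiH](CC)CC)
Why: Rhodium-catalysed 1,4-hydrosilylation of the enal gives the silyl enol ether directly and should be faster than hydrosilylation of the hindered isolated vinyl group.

**Step 11**
Reactants: 16 silyl enol ether
Product: 17 methyl 2-(bromomethyl)-3-(dimethoxymethyl)-3-formyl-5-methyl-1-vinylcyclopentane-1-carboxylate (CO2Me, CH2Br, CHO and CH3 on one face; vinyl and CH(OMe)2 on the other)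
Conditions: HC(OMe)3, Me3SiOTf (10 mol %), CH2Cl2, −78 °C
Reagents that add atoms: trimethyl orthoformate (COC(OC)OC)
Why: Mukaiyama-type addition of the enol silane to the dimethoxycarbenium ion, which approaches C3a anti to the neighbouring CH2Br group (and to the 1,3-cis methyl), so the quaternary centre forms with the masked formyl group trans and the free formyl group cis to CH2Br.

**Step 12**
Reactants: 17 aldehyde acetal
Product: 19 methyl 2-(bromomethyl)-3-(dimethoxymethyl)-3-[(1S)-1-hydroxy-2-oxopropyl]-5-methyl-1-vinylcyclopentane-1-carboxylate, via enol ether adduct 18 (not isolated)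
Conditions: ethyl vinyl ether, t-BuLi, THF, −78 → 0 °C; MgBr2·OEt2, −78 °C; then 17, −78 °C; then 0.5 M HCl, THF, 0 °C
Reagents that add atoms: ethyl vinyl ether (C=COCC); water (O)
Why: Chelate-controlled 1,2-addition of an acetyl-anion equivalent, in which magnesium bridges the aldehyde oxygen and an acetal oxygen and the nucleophile attacks from the side of the ring CH2 (C3) and not of the substituted C8a, setting the C4 carbinol, after which the enol ether is hydrolysed much faster than the dimethyl acetal.

**Step 13**
Reactants: 19 α-hydroxy methyl ketone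
Product: 20 triethylsilyl ether of 19
Conditions: Et3SiCl, imidazole, DMAP (cat.), DMF, 20 °C
Reagents that add atoms: chlorotriethylsilane (CC[Si](Cl)(CC)CC)
Why: Silylation of the hindered secondary alcohol removes the only acidic O–H before ylide chemistry and blocks ring closure of the oxygen onto the primary bromide.

**Step 14**
Reactants: 20 bromo ketone; 21 vinyltriphenylphosphonium bromide
Product: 23 methyl 3a-(dimethoxymethyl)-2,5-dimethyl-4-[(triethylsilyl)oxy]-1-vinyl-1,2,3,3a,4,7,8,8a-octahydroazulene-1-carboxylate (cis-fused), via phosphonium ylide 22 (not isolated)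
Conditions: 21 (2 equiv), (Me3Si)3SiH, Ir[dF(CF3)ppy]2(dtbbpy)PF6 (1 mol %), Cs2CO3, MeCN, blue LEDs, 25 °C, then 50 °C
Reagents that add atoms: none
Why: Proposed new method: under blue light the excited iridium photocatalyst launches a silyl radical (oxidation of bromide, then hydrogen transfer from the silane) that abstracts bromine from 20; the primary C8 radical adds to the β-carbon of the vinylphosphonium ion (bond C7–C8), the α-phosphonio radical is reduced by the reduced photocatalyst to ylide 22 (Cs2CO3 returns any ylide that is protonated), and 22 olefinates the methyl ketone (bond C5=C6) with loss of Ph3PO. The closest known reaction types are the anionic vinylphosphonium (Schweizer-type) annulation, radical additions to vinylphosphonium salts, silyl-radical bromine abstraction from alkyl bromides under photoredox conditions and the photoredox three-component olefination of a radical precursor, a vinylphosphonium salt and a carbonyl compound; new is the pairing of a halide-derived radical with an intramolecular ketone Wittig reaction to close a seven-membered ring. Ring A closes in the Wittig stage by 7-exo-trig attack of the ylide carbon on the ketone carbon, and the ring allows only the Z-alkene. No stereocentre is created: the cis ring fusion is dictated by the cis arrangement of the CH2Br arm on C8a and the acyl arm on C3a set in steps 2 and 11, and the mild carbonate base should leave C4 unepimerised. The step needs capture of the nucleophilic primary radical by the electron-poor vinylphosphonium ion to outrun hydrogen transfer and cyclisation, and the ylide to choose the ketone over the ester; closure onto the C1 vinyl group would be 4-exo or 5-endo, and the ester stands on a quaternary carbon and is far less electrophilic than the ketone.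

**Step 15**
Reactants: 23 vinyl hydroazulene; 24 4-bromofuran-2(5H)-one
Product: 26 methyl 3a-(dimethoxymethyl)-2,5-dimethyl-1-[2-(5-oxo-2,5-dihydrofuran-3-yl)ethyl]-4-[(triethylsilyl)oxy]-1,2,3,3a,4,7,8,8a-octahydroazulene-1-carboxylate, via alkylborane 25 (not isolated)
Conditions: 9-BBN, THF, 0 → 50 °C; then 24, PdCl2(dppf) (5 mol %), AsPh3, Cs2CO3 (aq.), DMF, 25 → 40 °C
Reagents that add atoms: none
Why: Anti-Markovnikov hydroboration of the monosubstituted alkene (9-BBN should not touch the trisubstituted ring alkene) followed by B-alkyl Suzuki–Miyaura coupling with the β-bromobutenolide, whose lactone ring fixes the geometry that becomes the Z-configured ene-diol.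

**Step 16**
Reactants: 26 butenolide ester
Product: 27 triol: dimethyl acetal and C4 triethylsilyl ether of the target
Conditions: iBu2AlH (8 equiv), CH2Cl2, −78 → 0 °C; aq. potassium sodium tartrate
Reagents that add atoms: none
Why: 1,2-Selective hydride reduction turns the butenolide into the (Z)-2-ene-1,4-diol and the hindered methyl ester into the neopentyl CH2OH, while acetal and silyl ether are inert.

**Step 17**
Reactants: 27 protected triol
Product: 28 (1R,2R,3aR,4R,8aR)-4-hydroxy-1-(hydroxymethyl)-1-[(3Z)-5-hydroxy-3-(hydroxymethyl)pent-3-en-1-yl]-2,5-dimethyl-2,3,4,7,8,8a-hexahydroazulene-3a(1H)-carbaldehyde (CNP0338913.1)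
Conditions: 1 M HCl/THF (1:4), 0 → 20 °C
Reagents that add atoms: water (O)
Why: Dilute acid hydrolysis of the dimethyl acetal and of the triethylsilyl ether releases the aldehyde and the C4 hydroxyl; the formyl carbon sits on a quaternary centre (no epimerisation) and trans to the C1 CH2OH group, so no bridging hemiacetal should form.

**Compound list**
1 | 5-hydroxyfuran-2(5H)-one | O=C1C=CC(O)O1 | starting material
2 | (+)-menthol, (1S,2R,5S)-5-methyl-2-(propan-2-yl)cyclohexan-1-ol | C[C@H]1CC[C@@H]([C@H](C1)O)C(C)C | starting material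
3 | (5S)-5-[(1S,2R,5S)-menthyloxy]furan-2(5H)-one | C[C@H]1CC[C@@H]([C@H](C1)O[C@@H]2C=CC(=O)O2)C(C)C | intermediate
4 | (E)-penta-1,3-diene | C=C/C=C/C | starting material
5 | 3-(menthyloxy)-7-methyl-3a,4,7,7a-tetrahydro-2-benzofuran-1(3H)-one, cis-fused, methyl cis to C=O, menthyloxy cis to the ring-fusion hydrogens | C[C@H]1CC[C@@H]([C@H](C1)O[C@@H]2[C@H]3CC=C[C@@H](C)[C@H]3C(=O)O2)C(C)C | intermediate
6 | acetaldehyde | CC=O | starting material
7 | 7a-(1-hydroxyethyl)-3-(menthyloxy)-7-methyl-3a,4,7,7a-tetrahydro-2-benzofuran-1(3H)-one (carbinol mixture) | C[C@H]1CC[C@@H]([C@H](C1)O[C@@H]2[C@H]3CC=C[C@@H](C)[C@]3(C(=O)O2)C(C)O)C(C)C | intermediate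
8 | 3-(menthyloxy)-7-methyl-7a-vinyl-3a,4,7,7a-tetrahydro-2-benzofuran-1(3H)-one | C[C@H]1CC[C@@H]([C@H](C1)O[C@@H]2[C@H]3CC=C[C@@H](C)[C@]3(C(=O)O2)C=C)C(C)C | intermediate
9 | 3-hydroxy-7-methyl-7a-vinyl-3a,4,7,7a-tetrahydro-2-benzofuran-1(3H)-one (lactol, mixture at C3) | OC1[C@H]2CC=C[C@@H](C)[C@]2(C(=O)O1)C=C | intermediate (not isolated)
10 | 7-methyl-7a-vinyl-3a,4,7,7a-tetrahydro-2-benzofuran-1(3H)-one, cis-fused | C1[C@H]2CC=C[C@@H](C)[C@]2(C(=O)O1)C=C | intermediate
11 | 2-(bromomethyl)-6-methyl-1-vinylcyclohex-4-ene-1-carboxylic acid, all-cis | BrC[C@H]1CC=C[C@@H](C)[C@]1(C(=O)O)C=C | intermediate (not isolated)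
12 | methyl 2-(bromomethyl)-6-methyl-1-vinylcyclohex-4-ene-1-carboxylate | BrC[C@H]1CC=C[C@@H](C)[C@]1(C(=O)OC)C=C | intermediate
13 | methyl 4-(bromomethyl)-2-methyl-3-vinyl-7-oxabicyclo[4.1.0]heptane-3-carboxylate | BrC[C@H]1CC2OC2[C@@H](C)[C@]1(C(=O)OC)C=C | intermediate
14 | 3-(bromomethyl)-4-(methoxycarbonyl)-5-methyl-4-vinylhexanedial | BrC[C@@H](CC=O)[C@@](C(=O)OC)(C=C)[C@H](C)C=O | intermediate
15 | methyl 5-(bromomethyl)-4-formyl-2-methyl-1-vinylcyclopent-3-ene-1-carboxylate | BrC[C@H]1C(C=O)=C[C@@H](C)[C@]1(C(=O)OC)C=C | intermediate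
16 | methyl 2-(bromomethyl)-5-methyl-3-{[(triethylsilyl)oxy]methylidene}-1-vinylcyclopentane-1-carboxylate | BrC[C@H]1C(=CO[Si](CC)(CC)CC)C[C@@H](C)[C@]1(C(=O)OC)C=C | intermediate
17 | methyl 2-(bromomethyl)-3-(dimethoxymethyl)-3-formyl-5-methyl-1-vinylcyclopentane-1-carboxylate | BrC[C@H]1[C@](C(OC)OC)(C[C@@H](C)[C@]1(C(=O)OC)C=C)C=O | intermediate
18 | methyl 2-(bromomethyl)-3-(dimethoxymethyl)-3-(2-ethoxy-1-hydroxyprop-2-en-1-yl)-5-methyl-1-vinylcyclopentane-1-carboxylate | BrC[C@H]1[C@](C(OC)OC)(C[C@@H](C)[C@]1(C(=O)OC)C=C)[C@@H](C(=C)OCC)O | intermediate (not isolated)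
19 | methyl 2-(bromomethyl)-3-(dimethoxymethyl)-3-[(1S)-1-hydroxy-2-oxopropyl]-5-methyl-1-vinylcyclopentane-1-carboxylate | BrC[C@H]1[C@](C(OC)OC)(C[C@@H](C)[C@]1(C(=O)OC)C=C)[C@@H](C(C)=O)O | intermediate
20 | triethylsilyl ether of 19 | BrC[C@H]1[C@](C(OC)OC)(C[C@@H](C)[C@]1(C(=O)OC)C=C)[C@@H](C(C)=O)O[Si](CC)(CC)CC | intermediate
21 | vinyltriphenylphosphonium bromide | C=C[P+](c1ccccc1)(c1ccccc1)c1ccccc1.[Br-] | starting material
22 | phosphonium ylide from 20 and 21 | c1ccccc1P(c1ccccc1)(c1ccccc1)=CCC[C@H]2[C@](C(OC)OC)(C[C@@H](C)[C@]2(C(=O)OC)C=C)[C@@H](C(C)=O)O[Si](CC)(CC)CC | intermediate (not isolated)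
23 | methyl 3a-(dimethoxymethyl)-2,5-dimethyl-4-[(triethylsilyl)oxy]-1-vinyl-1,2,3,3a,4,7,8,8a-octahydroazulene-1-carboxylate | CC1=CCC[C@H]2[C@](C(OC)OC)(C[C@@H](C)[C@]2(C(=O)OC)C=C)[C@@H]1O[Si](CC)(CC)CC | intermediate
24 | 4-bromofuran-2(5H)-one | O=C1C=C(Br)CO1 | starting material
25 | B-alkyl-9-borabicyclo[3.3.1]nonane from 23 | CC1=CCC[C@H]2[C@](C(OC)OC)(C[C@@H](C)[C@]2(C(=O)OC)CCB3C4CCCC3CCC4)[C@@H]1O[Si](CC)(CC)CC | intermediate (not isolated)
26 | methyl 3a-(dimethoxymethyl)-2,5-dimethyl-1-[2-(5-oxo-2,5-dihydrofuran-3-yl)ethyl]-4-[(triethylsilyl)oxy]-1,2,3,3a,4,7,8,8a-octahydroazulene-1-carboxylate | CC1=CCC[C@H]2[C@](C(OC)OC)(C[C@@H](C)[C@]2(C(=O)OC)CCC3=CC(=O)OC3)[C@@H]1O[Si](CC)(CC)CC | intermediate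
27 | dimethyl acetal and C4 triethylsilyl ether of the target | CC1=CCC[C@H]2[C@](C(OC)OC)(C[C@@H](C)[C@]2(CO)CC/C(=C/CO)CO)[C@@H]1O[Si](CC)(CC)CC | intermediate
28 | CNP0338913.1, (1R,2R,3aR,4R,8aR)-4-hydroxy-1-(hydroxymethyl)-1-[(3Z)-5-hydroxy-3-(hydroxymethyl)pent-3-en-1-yl]-2,5-dimethyl-2,3,4,7,8,8a-hexahydroazulene-3a(1H)-carbaldehyde | CC1=CCC[C@H]2[C@](C=O)(C[C@@H](C)[C@]2(CO)CC/C(=C/CO)CO)[C@@H]1O | target

**Totals**
Total step count: 17. Longest linear sequence: 17 steps (1 → 28); the other numbered starting materials are purchased.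

**Steps most likely to fail**

Step 14 (proposed new method). What may go wrong: hydrogen transfer to the primary radical before it reaches the vinylphosphonium ion, and protonation or acylation of the ylide before ring closure. The fallback sets out from 20 and returns at 23, and splits the event into two known operations. A tin hydride Giese reaction (Bu3SnH by syringe pump, AIBN, 21, MeCN/benzene, 80 °C) should give the alkyltriphenylphosphonium bromide F1, which is isolated by precipitation. Deprotonation with KN(SiMe3)2 in THF at high dilution (−78 → 40 °C) should then give ylide 22 and, by intramolecular Wittig reaction, 23.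

Step 12. What may go wrong: poor facial selectivity at C4 if the magnesium chelate does not form, and closure of the alkoxide onto the neighbouring bromide or ester if the quench is not cold. The fallback sets out from 17 and returns at 18, and moves the control from the substrate to the reagent. Addition of 1-ethoxyvinyllithium without magnesium salt should give 18 together with its C4 epimer, the epi-alcohol F2. The mixture is oxidised with triacetoxyperiodinane (DMP, NaHCO3, CH2Cl2) to the 2-ethoxy enone F3. Corey–Bakshi–Shibata reduction ((S)-Me-CBS oxazaborolidine, catecholborane, toluene, −78 °C, the quaternary ring carbon acting as the large group) should return 18, which is hydrolysed to 19 as in step 12.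

Step 15. What may go wrong: sluggish hydroboration and transmetalation next to the quaternary carbon, and base-induced decomposition of the bromobutenolide. The fallback sets out from 23 and returns at 26, and replaces the alkylborane coupling by an organozinc coupling. Hydroboration (9-BBN, via 25) with NaOH/H2O2 work-up should give the primary alcohol F4, and I2/PPh3/imidazole the primary iodide F5. Zinc insertion (Zn dust, LiCl, THF) should give the alkylzinc iodide F6. Negishi coupling with 24 under zerovalent palladium, Pd(PPh3)4, then gives 26.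

**Further compounds**
F1 | step 14 | alkyltriphenylphosphonium bromide from 20 and 21 | c1ccccc1[P+](c1ccccc1)(c1ccccc1)CCC[C@H]2[C@](C(OC)OC)(C[C@@H](C)[C@]2(C(=O)OC)C=C)[C@@H](C(C)=O)O[Si](CC)(CC)CC.[Br-]
F2 | step 12 | C4 epimer of 18 (epi-alcohol) | BrC[C@H]1[C@](C(OC)OC)(C[C@@H](C)[C@]1(C(=O)OC)C=C)[C@H](C(=C)OCC)O
F3 | step 12 | methyl 2-(bromomethyl)-3-(dimethoxymethyl)-3-(2-ethoxyprop-2-enoyl)-5-methyl-1-vinylcyclopentane-1-carboxylate | BrC[C@H]1[C@](C(OC)OC)(C[C@@H](C)[C@]1(C(=O)OC)C=C)C(=O)C(=C)OCC
F4 | step 15 | 1-(2-hydroxyethyl) analogue of 23 | CC1=CCC[C@H]2[C@](C(OC)OC)(C[C@@H](C)[C@]2(C(=O)OC)CCO)[C@@H]1O[Si](CC)(CC)CC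
F5 | step 15 | 1-(2-iodoethyl) analogue of 23 | CC1=CCC[C@H]2[C@](C(OC)OC)(C[C@@H](C)[C@]2(C(=O)OC)CCI)[C@@H]1O[Si](CC)(CC)CC
F6 | step 15 | alkylzinc iodide from F5 | CC1=CCC[C@H]2[C@](C(OC)OC)(C[C@@H](C)[C@]2(C(=O)OC)CC[Zn]I)[C@@H]1O[Si](CC)(CC)CC
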